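**Strategy.** The six-membered ring of the oxo end group (C-1 to C-6, carotenoid numbering) is cut across C-2–C-3 and C-6–C-1. Its C-4=C-5 double bond, flanked by carbonyl C-3 and stereogenic C-6, is a cyclohexene retron. A vinylketene acetal supplies C-3 to C-6 and already carries the acetylenic C-7 to C-11 chain; 2-methyl-1-nitropropene supplies CMe2 (C-1) and C-2. One Diels–Alder step forms both bonds, the quaternary carbon and, after hydrolysis, the enone. Denitration, reduction, lipase resolution and a C15 + C10 + C15 Wittig union give the C2-symmetric 3,3'-diol; oxidation of one allylic alcohol restores the ring ketone.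

Key step: step 3

Remark 1: ring positions in the text use carotenoid numbering (C-1 = CMe2, C-2 = CH2, C-3 = carbonyl or carbinol carbon, C-4=C-5 = ring olefin, C-6 = ring carbon bearing the chain).
Remark 2: the side-chain carbinol carbon that comes from racemic 1 is carried as an epimer mixture, is written without descriptor and disappears in step 8.
Remark 3: racemates 7–9 (one ring stereocentre) are written without descriptor; racemates 10 and 11 (defined trans relation) are written as both enantiomers joined by a dot.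
Remark 4: 2 is used as the pure Z isomer, taken from the commercial E/Z mixture by chromatography.

Step 1
Reactants: 1 3-methylpent-1-en-4-yn-3-ol (racemic); 2 methyl (2Z)-4-bromo-3-methylbut-2-enoate
Product: 3 methyl (2Z)-7-hydroxy-3,7-dimethylnona-2,8-dien-5-ynoate
Conditions: CuI (10 mol%), K2CO3, Bu4NI (cat.), DMF, 20 °C
Reagents that add atoms: none
Why: copper-catalysed alkyne–allyl halide coupling (SN2 alkylation of the copper acetylide by the primary allylic bromide) under a weak carbonate base should give the skipped enyne without touching the tertiary alcohol or isomerising the Z-enoate; no stereocentre is formed.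

Step 2
Reactants: 3 methyl (2Z)-7-hydroxy-3,7-dimethylnona-2,8-dien-5-ynoate
Product: 5 {[(3E)-1-methoxy-3,7-dimethyl-7-(trimethylsilyloxy)nona-1,3,8-trien-5-yn-1-yl]oxy}trimethylsilane, via dilithium dienolate 4 (not isolated)
Conditions: LiN(i-Pr)2 (2.2 equiv), THF, −78 °C; Me3SiCl (2.5 equiv), −78 → 0 °C; non-aqueous work-up
Reagents that add atoms: chlorotrimethylsilane, C[Si](C)(C)Cl
Why: kinetic γ-deprotonation of the Z-enoate at the CH2 that is cis to the ester and also propargylic (extended enolate formation), then O-silylation, should give the vinylketene acetal; allylic strain in the cisoid enolisation geometry places the alkynyl group outside (new olefin E), and the tertiary alkoxide is silylated in the same pot.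

Step 3
Reactants: 5 {[(3E)-1-methoxy-3,7-dimethyl-7-(trimethylsilyloxy)nona-1,3,8-trien-5-yn-1-yl]oxy}trimethylsilane; 6 2-methyl-1-nitroprop-1-ene
Product: 8 4-(3-hydroxy-3-methylpent-4-en-1-yn-1-yl)-3,5,5-trimethyl-6-nitrocyclohex-2-en-1-one (racemic), via silyl ketal cycloadduct 7 (not isolated)
Conditions: toluene, 80 °C, sealed tube; then 1 M HCl, THF, 0 °C
Reagents that add atoms: none
Why: Normal-electron-demand [4+2] cycloaddition of a 1-alkoxy-1-silyloxy diene with a nitroalkene, concerted but strongly asynchronous, with the bond from the diene terminus to CMe2 leading; the closest known reaction type is the Diels–Alder reaction of ketene-acetal dienes with nitroalkenes. The carbocycle closes by intermolecular [4+2] cycloaddition, the diene termini (future C-3 and C-6) bonding to the nitro-bearing carbon (future C-2) and to CMe2 (future C-1); no other ring is formed. The new stereocentre at C-6 arises without absolute control (racemate, resolved in step 7), the nitro-bearing carbon is erased in step 4, and CMe2 is not stereogenic. The step needs regioselectivity, which the matched polarisation secures: the nucleophilic terminus remote from the two oxygens attacks the β-carbon of the nitroalkene, and the ketene-acetal carbon ends next to the nitro group. It also needs the diene to react as a 4π unit, not at its α-carbon; the E geometry from step 2 (alkynyl outside) and the 3-methyl group favour the s-cis form. Mild acid then hydrolyses the mixed methyl silyl ketal to the conjugated ketone and frees the tertiary alcohol.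

Step 4
Reactants: 8 4-(3-hydroxy-3-methylpent-4-en-1-yn-1-yl)-3,5,5-trimethyl-6-nitrocyclohex-2-en-1-one (racemic)
Product: 9 4-(3-hydroxy-3-methylpent-4-en-1-yn-1-yl)-3,5,5-trimethylcyclohex-2-en-1-one (racemic)
Conditions: Bu3SnH (1.3 equiv), AIBN (0.2 equiv), toluene, 80 °C
Reagents that add atoms: none
Why: radical chain denitration of an α-nitro ketone (tin radical adds to the nitro group, C–N homolysis gives the α-keto radical, H transfer from Bu3SnH) should leave the ring CH2; the nitro group reacts much faster than the internal alkyne, and the neutral conditions keep the C-6 stereocentre and the olefin position intact.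

Step 5
Reactants: 9 4-(3-hydroxy-3-methylpent-4-en-1-yn-1-yl)-3,5,5-trimethylcyclohex-2-en-1-one (racemic)
Product: 10 rac-(1S,4S)-4-(3-hydroxy-3-methylpent-4-en-1-yn-1-yl)-3,5,5-trimethylcyclohex-2-en-1-ol
Conditions: KHB(s-Bu)3 (K-Selectride, 2.3 equiv), THF, −78 °C; aq. NH4Cl; chromatography
Reagents that add atoms: none
Why: 1,2-reduction of a β,β-disubstituted enone by a bulky trialkylborohydride, in which hydride should enter anti to the pseudo-axial methyl of the CMe2 group, that is, on the face of the pseudo-axial alkynyl group, so that the hydroxyl ends up trans to the side chain; any cis isomer is removed by chromatography.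

Step 6
Reactants: 10 rac-(1S,4S)-4-(3-hydroxy-3-methylpent-4-en-1-yn-1-yl)-3,5,5-trimethylcyclohex-2-en-1-ol
Product: 11 rac-(1S,4S)-4-[(1E)-3-hydroxy-3-methylpenta-1,4-dien-1-yl]-3,5,5-trimethylcyclohex-2-en-1-ol
Conditions: NaAlH2(OCH2CH2OMe)2 (Red-Al, 3.5 equiv), THF, 0 → 20 °C; aq. potassium sodium tartrate
Reagents that add atoms: none
Why: hydroxyl-directed trans-hydroalumination of the propargylic alkoxide and protonolysis (aluminium hydride reduction of a propargylic alcohol) should give the E-olefin only, leaving the ring stereocentres, the vinyl group and the ring olefin untouched.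

Step 7
Reactants: 11 rac-(1S,4S)-4-[(1E)-3-hydroxy-3-methylpenta-1,4-dien-1-yl]-3,5,5-trimethylcyclohex-2-en-1-ol
Product: 12 (1S,4S)-4-[(1E)-3-hydroxy-3-methylpenta-1,4-dien-1-yl]-3,5,5-trimethylcyclohex-2-en-1-yl acetate
Conditions: lipase PS (Burkholderia cepacia, immobilised), vinyl acetate (3 equiv), t-BuOMe, 30 °C, to about half conversion; chromatography
Reagents that add atoms: vinyl acetate, CC(=O)OC=C
Why: lipase-catalysed kinetic resolution by transesterification, in which the empirical size rule for secondary alcohols (CH2–CMe2 flank as the large group) predicts acylation of the (1S)-carbinol, so that the (1S,4S)-acetate is separated from the unreacted (1R,4R)-alcohol and both ring stereocentres become absolute; the tertiary alcohol is inert.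

Step 8
Reactants: 12 (1S,4S)-4-[(1E)-3-hydroxy-3-methylpenta-1,4-dien-1-yl]-3,5,5-trimethylcyclohex-2-en-1-yl acetate
Product: 13 [(2E,4E)-5-[(1S,4S)-4-acetoxy-2,6,6-trimethylcyclohex-2-en-1-yl]-3-methylpenta-2,4-dien-1-yl]triphenylphosphonium bromide
Conditions: PPh3·HBr (1.05 equiv), MeOH/CH2Cl2, 0 → 20 °C; crystallisation
Reagents that add atoms: triphenylphosphine hydrobromide, [Br-].[PH+](c1ccccc1)(c1ccccc1)c1ccccc1
Why: SN1 ionisation of the tertiary doubly allylic alcohol and capture of the pentadienyl cation by PPh3 at its unhindered terminus (the vinyl carbinol to C15 phosphonium salt transformation) should give the conjugated salt, crystallised as the (2E,4E) isomer; the ring oxygen stays protected as the acetate and the acid is consumed as water forms.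

Step 9
Reactants: 13 [(2E,4E)-5-[(1S,4S)-4-acetoxy-2,6,6-trimethylcyclohex-2-en-1-yl]-3-methylpenta-2,4-dien-1-yl]triphenylphosphonium bromide (2.2 equiv); 14 (2E,4E,6E)-2,7-dimethylocta-2,4,6-trienedial
Product: 18 (3S,6S,3'S,6'S)-ε,ε-carotene-3,3'-diol, via phosphorus ylide 15 (not isolated), via C25 acetoxy aldehyde 16 (not isolated), via C40 diacetate 17 (not isolated)
Conditions: NaOMe (2.3 equiv), CH2Cl2/MeOH, 0 → 20 °C; then NaOMe (0.5 equiv), MeOH, 20 °C; then EtOH, reflux; crystallisation
Reagents that add atoms: none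
Why: twofold Wittig olefination of the dial by the semi-stabilised allylic ylide (C15 + C10 + C15 assembly), methanolysis of both acetates by NaOMe in the same pot, and heating to secure the all-E polyene should give the crystalline diol; the ring stereocentres are not touched because no ring ketone is present yet.

Step 10
Reactants: 18 (3S,6S,3'S,6'S)-ε,ε-carotene-3,3'-diol
Product: 19 (3S,6S,6'S)-3-hydroxy-ε,ε-caroten-3'-one (CNP0344065.1)
Conditions: activated MnO2 (excess), CH2Cl2, 20 °C, stopped near half conversion of the carbinols; chromatography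
Reagents that add atoms: none
Why: MnO2 oxidises only allylic alcohols and works under neutral conditions, so the base-sensitive C-6 stereocentre next to the new enone should not epimerise; because the two carbinols are equivalent, the reaction is stopped at partial conversion and the mono-ketone is separated from recovered 18 (recycled) and the diketone.

**Compound list**

1 | 3-methylpent-1-en-4-yn-3-ol (racemic) | C=CC(C)(O)C#C | starting material
2 | methyl (2Z)-4-bromo-3-methylbut-2-enoate | COC(=O)/C=C(/C)CBr | starting material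
3 | methyl (2Z)-7-hydroxy-3,7-dimethylnona-2,8-dien-5-ynoate | COC(=O)/C=C(/C)CC#CC(C)(O)C=C | intermediate
4 | dilithium (3E)-1-methoxy-3,7-dimethyl-7-oxidonona-1,3,8-trien-5-yn-1-olate | [Li+].[Li+].COC([O-])=C/C(C)=C/C#CC(C)([O-])C=C | intermediate (not isolated)
5 | {[(3E)-1-methoxy-3,7-dimethyl-7-(trimethylsilyloxy)nona-1,3,8-trien-5-yn-1-yl]oxy}trimethylsilane | COC(O[Si](C)(C)C)=C/C(C)=C/C#CC(C)(O[Si](C)(C)C)C=C | intermediate
6 | 2-methyl-1-nitroprop-1-ene | CC(C)=C[N+](=O)[O-] | starting material
7 | {[1-methoxy-3,5,5-trimethyl-4-(3-methyl-3-(trimethylsilyloxy)pent-4-en-1-yn-1-yl)-6-nitrocyclohex-2-en-1-yl]oxy}trimethylsilane (stereoisomer mixture) | COC1(O[Si](C)(C)C)C=C(C)C(C#CC(C)(O[Si](C)(C)C)C=C)C(C)(C)C1[N+](=O)[O-] | intermediate (not isolated)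
8 | 4-(3-hydroxy-3-methylpent-4-en-1-yn-1-yl)-3,5,5-trimethyl-6-nitrocyclohex-2-en-1-one (racemic) | CC1=CC(=O)C([N+](=O)[O-])C(C)(C)C1C#CC(C)(O)C=C | intermediate
9 | 4-(3-hydroxy-3-methylpent-4-en-1-yn-1-yl)-3,5,5-trimethylcyclohex-2-en-1-one (racemic) | CC1=CC(=O)CC(C)(C)C1C#CC(C)(O)C=C | intermediate
10 | rac-(1S,4S)-4-(3-hydroxy-3-methylpent-4-en-1-yn-1-yl)-3,5,5-trimethylcyclohex-2-en-1-ol (trans) | C=CC(C)(O)C#C[C@@H]1C(C)=C[C@@H](O)CC1(C)C.C=CC(C)(O)C#C[C@H]1C(C)=C[C@H](O)CC1(C)C | intermediate
11 | rac-(1S,4S)-4-[(1E)-3-hydroxy-3-methylpenta-1,4-dien-1-yl]-3,5,5-trimethylcyclohex-2-en-1-ol (trans) | C=CC(C)(O)/C=C/[C@@H]1C(C)=C[C@@H](O)CC1(C)C.C=CC(C)(O)/C=C/[C@H]1C(C)=C[C@H](O)CC1(C)C | intermediate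
12 | (1S,4S)-4-[(1E)-3-hydroxy-3-methylpenta-1,4-dien-1-yl]-3,5,5-trimethylcyclohex-2-en-1-yl acetate | C=CC(C)(O)/C=C/[C@@H]1C(C)=C[C@@H](OC(C)=O)CC1(C)C | intermediate
13 | [(2E,4E)-5-[(1S,4S)-4-acetoxy-2,6,6-trimethylcyclohex-2-en-1-yl]-3-methylpenta-2,4-dien-1-yl]triphenylphosphonium bromide | [Br-].C(/C=C(C)/C=C/[C@@H]1C(C)=C[C@@H](OC(C)=O)CC1(C)C)[P+](c1ccccc1)(c1ccccc1)c1ccccc1 | intermediate
14 | (2E,4E,6E)-2,7-dimethylocta-2,4,6-trienedial | O=C/C(C)=C/C=C/C=C(C)/C=O | starting material
15 | (1S,4S)-3,5,5-trimethyl-4-[(1E,3E)-3-methyl-5-(triphenylphosphoranylidene)penta-1,3-dien-1-yl]cyclohex-2-en-1-yl acetate | c1ccccc1P(c1ccccc1)(c1ccccc1)=C/C=C(C)/C=C/[C@@H]1C(C)=C[C@@H](OC(C)=O)CC1(C)C | intermediate (not isolated)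
16 | (2E,4E,6E,8E,10E,12E)-13-[(1S,4S)-4-acetoxy-2,6,6-trimethylcyclohex-2-en-1-yl]-2,7,11-trimethyltrideca-2,4,6,8,10,12-hexaenal | O=C/C(C)=C/C=C/C=C(C)/C=C/C=C(C)/C=C/[C@@H]1C(C)=C[C@@H](OC(C)=O)CC1(C)C | intermediate (not isolated)
17 | (3S,6S,3'S,6'S)-ε,ε-carotene-3,3'-diyl diacetate | CC1=C[C@@H](OC(C)=O)CC(C)(C)[C@@H]1/C=C/C(C)=C/C=C/C(C)=C/C=C/C=C(C)/C=C/C=C(C)/C=C/[C@@H]1C(C)=C[C@@H](OC(C)=O)CC1(C)C | intermediate (not isolated)
18 | (3S,6S,3'S,6'S)-ε,ε-carotene-3,3'-diol | CC1=C[C@@H](O)CC(C)(C)[C@@H]1/C=C/C(C)=C/C=C/C(C)=C/C=C/C=C(C)/C=C/C=C(C)/C=C/[C@@H]1C(C)=C[C@@H](O)CC1(C)C | intermediate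
19 | (3S,6S,6'S)-3-hydroxy-ε,ε-caroten-3'-one | CC1=CC(=O)CC(C)(C)[C@@H]1/C=C/C(C)=C/C=C/C(C)=C/C=C/C=C(C)/C=C/C=C(C)/C=C/[C@@H]1C(C)=C[C@@H](O)CC1(C)C | target

**Step count and risks**

Total step count: 10. Longest linear sequence: 10 steps (1 or 2 → 19; 13 is used twice in step 9).

Most likely to fail, step 3: the cycloaddition may stall because a quaternary carbon must be joined to a tertiary one, or the diene may be attacked at its α-carbon (acyclic Michael adducts, cyclic nitronates) instead of reacting as a 4π unit. The fallback sets out from 3 and comes back at 9, forming the same two ring bonds in a polar, stepwise way. Ester 3 and commercial 4-methylpent-3-en-2-one are treated with KOt-Bu in t-BuOH/THF. Conjugate addition of the extended enolate through its γ-carbon should give the keto ester methyl 4-(3-hydroxy-3-methylpent-4-en-1-yn-1-yl)-3,5,5-trimethyl-7-oxooct-2-enoate F1. Under the same conditions Claisen condensation should close F1 to the acetyl enone 6-acetyl-4-(3-hydroxy-3-methylpent-4-en-1-yn-1-yl)-3,5,5-trimethylcyclohex-2-en-1-one F2 (the dimedone-type sequence). Retro-Claisen deacetylation of F2 with NaOMe in MeOH and mild acid work-up would then give 9.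

Most likely to fail, step 7: the enzyme may discriminate the enantiomers of 11 poorly or acylate the hindered carbinol too slowly, and cis material carried over from step 5 would not be removed. The fallback sets out from 9 and comes back at 12, introducing absolute configuration by reagent control. Racemic 9 is reduced with (R)-Me-CBS oxazaborolidine and catecholborane (toluene, −78 °C), assuming the olefinic flank of the ketone acts as the large group. Hydride is then delivered to the same carbonyl face of both enantiomers, so one gives the trans alcohol (1S,4S)-4-(3-hydroxy-3-methylpent-4-en-1-yn-1-yl)-3,5,5-trimethylcyclohex-2-en-1-ol F3 and the other the cis alcohol (1S,4R)-4-(3-hydroxy-3-methylpent-4-en-1-yn-1-yl)-3,5,5-trimethylcyclohex-2-en-1-ol F4. These are diastereomers and are separated by chromatography. Reduction of F3 as in step 6 should give the single-enantiomer diol (1S,4S)-4-[(1E)-3-hydroxy-3-methylpenta-1,4-dien-1-yl]-3,5,5-trimethylcyclohex-2-en-1-ol F5. Ac2O in pyridine acetylates only its secondary hydroxyl and gives 12.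

Most likely to fail, step 10: the two allylic carbinols of 18 are equivalent, so over-oxidation to the diketone cannot be suppressed and the mono-ketone forms only as part of a statistical mixture. The fallback sets out from 13 and 14 and comes back at 19, differentiating the two ends by the acetate that 13 already carries.
- 13 (1 equiv) and 14 (3 equiv) with NaOMe in CH2Cl2/MeOH should give, via 15 and 16 and methanolysis of the acetate, the hydroxy aldehyde (2E,4E,6E,8E,10E,12E)-13-[(1S,4S)-4-hydroxy-2,6,6-trimethylcyclohex-2-en-1-yl]-2,7,11-trimethyltrideca-2,4,6,8,10,12-hexaenal F6.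
- A second Wittig reaction of F6 with 13 under neutral conditions (1,2-epoxybutane, EtOH, reflux) keeps the acetate and should give the mono-acetate (3S,6S,3'S,6'S)-3'-hydroxy-ε,ε-caroten-3-yl acetate F7.
- MnO2 then oxidises the only free allylic alcohol to the oxo acetate (3S,6S,6'S)-3'-oxo-ε,ε-caroten-3-yl acetate F8.
- Neutral enzymatic hydrolysis of the acetate (Candida rugosa lipase, pH 7 buffer with acetone, 30 °C) would give 19 without exposing the oxo ring to base.

**Further compounds**

F1 | step 3 | methyl 4-(3-hydroxy-3-methylpent-4-en-1-yn-1-yl)-3,5,5-trimethyl-7-oxooct-2-enoate | COC(=O)C=C(C)C(C#CC(C)(O)C=C)C(C)(C)CC(C)=O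
F2 | step 3 | 6-acetyl-4-(3-hydroxy-3-methylpent-4-en-1-yn-1-yl)-3,5,5-trimethylcyclohex-2-en-1-one | CC1=CC(=O)C(C(C)=O)C(C)(C)C1C#CC(C)(O)C=C
F3 | step 7 | (1S,4S)-4-(3-hydroxy-3-methylpent-4-en-1-yn-1-yl)-3,5,5-trimethylcyclohex-2-en-1-ol (single enantiomer) | C=CC(C)(O)C#C[C@@H]1C(C)=C[C@@H](O)CC1(C)C
F4 | step 7 | (1S,4R)-4-(3-hydroxy-3-methylpent-4-en-1-yn-1-yl)-3,5,5-trimethylcyclohex-2-en-1-ol | C=CC(C)(O)C#C[C@H]1C(C)=C[C@@H](O)CC1(C)C
F5 | step 7 | (1S,4S)-4-[(1E)-3-hydroxy-3-methylpenta-1,4-dien-1-yl]-3,5,5-trimethylcyclohex-2-en-1-ol (single enantiomer) | C=CC(C)(O)/C=C/[C@@H]1C(C)=C[C@@H](O)CC1(C)C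
F6 | step 10 | (2E,4E,6E,8E,10E,12E)-13-[(1S,4S)-4-hydroxy-2,6,6-trimethylcyclohex-2-en-1-yl]-2,7,11-trimethyltrideca-2,4,6,8,10,12-hexaenal | O=C/C(C)=C/C=C/C=C(C)/C=C/C=C(C)/C=C/[C@@H]1C(C)=C[C@@H](O)CC1(C)C
F7 | step 10 | (3S,6S,3'S,6'S)-3'-hydroxy-ε,ε-caroten-3-yl acetate | CC1=C[C@@H](OC(C)=O)CC(C)(C)[C@@H]1/C=C/C(C)=C/C=C/C(C)=C/C=C/C=C(C)/C=C/C=C(C)/C=C/[C@@H]1C(C)=C[C@@H](O)CC1(C)C
F8 | step 10 | (3S,6S,6'S)-3'-oxo-ε,ε-caroten-3-yl acetate | CC1=CC(=O)CC(C)(C)[C@@H]1/C=C/C(C)=C/C=C/C(C)=C/C=C/C=C(C)/C=C/C=C(C)/C=C/[C@@H]1C(C)=C[C@@H](OC(C)=O)CC1(C)C
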